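Carotenoid locants are used throughout. Ring A is the cyclohexane C1–C6 and ring B the dihydrofuran O/C5/C6/C7/C8. Ring C is the butenolide C9/C10/C11/C19/O, followed by the chain C12–C15, C15′–C12′ and C9′, the triple bond C8′≡C7′ and ring D (C1′–C6′).

## Analysis of the target

The molecule is a nor-carotenoid. Ring D (3′R-hydroxy-2,6,6-trimethylcyclohexene) is joined through C7′≡C8′ to an all-E tetraene with methyls on C9′ and C13. The chain ends in the Z-configured C11=C12 ylidene of butenolide ring C, whose α-carbon C9 is bonded to C8 of ring B, fused across C5–C6 to ring A. Three of the four stereocentres sit in the A/B bicycle: C3 (S), C5 (R) and C8 (R). The C3 hydroxyl lies on the face of the C5 methyl (anti to the C5–O bond), and the C8 lactone substituent is trans to the C5 methyl across ring B. C3′ (R) is isolated. Sensitive elements are the polyenyne (light, acid, and an E/Z-labile C9′=C12′ bond next to the triple bond), the ylidene lactone (bases, nucleophiles) and the doubly allylic ether at C8 (acid-induced epimerisation). The hard part is C5, a fully substituted ether carbon wedged between the gem-dimethyl carbon C1 and C6, whose configuration must be tied to that of C8 four atoms away. The strategy rests on one feature: C5 is β to C3. With C3 as a ketone and C4=C5 unsaturated, C5 is the β-carbon of a C3(=O)–C4=C5–C6=C7 dienone, and a hydroxyl on C8 can reach it only if C6=C7 is Z. The same ketone later delivers the C3 carbinol.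

## Retrosynthetic reasoning

**C14′–C15′ (31 ⇒ 23 + 30).** The chain is cut at a single bond between two E-disubstituted alkenes, giving dienyl iodide 23 and dienynyl stannane 30. A stereoretentive cross-coupling is chosen over an olefination because an ylide or sulfonyl carbanion on the ring D half would be delocalised through C9′=C12′. That bond, flanked by the small triple bond, isomerises easily. No protecting group is left for the last step.

**C15=C15′ handle (23 ⇒ 22 ⇒ 21 ⇒ 20).** The iodide comes from aldehyde 22 by one-carbon iodo-olefination. 22 comes from allylic alcohol 21 and this from silyl ether 20. An oxygen at C15 is the one handle that survives the iodide and palladium chemistry used to build ring C.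

**Ring C (20 ⇒ 19 ⇒ 18 ⇒ 17 ⇒ 13 + 16).** The lactone is opened at C9–C19 and C19–O. A carbonylation of Z-β-iodoenone 19 supplies C19 and lets the enol oxygen of the C11 ketone close the ring while creating C11=C12. 19 is the hydroiodination product of ynone 18, which comes from carbinol 17, made by joining C10 of alkyne 13 to C11 of aldehyde 16. This sequence uses the alkyne of 13 directly and brings in C11–C15 in one piece.

**C3 carbinol and alkyne (13 ⇒ 11).** The alcohol is traced to ketone 11. The two axial methyls on C1 and C5 block one face of the carbonyl, so hydride delivery gives the required 3S alcohol. The reduction also ends the reversibility of the preceding step.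

**O–C5, ring B (11 ⇒ 10), the key disconnection.** Cutting the tertiary ether bond gives Z-hydroxy-dienone 10. Forward, the C8 hydroxyl adds to C5 in a 5-exo-trig oxa-Michael reaction. This is the only cut that creates the quaternary ether carbon and ring B together from an acyclic-at-oxygen precursor with one preset stereocentre.

**Precursor 10 (10 ⇒ 7 ⇒ 6 ⇒ 5 ⇒ 4 ⇒ 3 ⇒ 1 + 2).** The Z geometry of C6=C7 is the critical point.
- A route that makes this alkene from a C6 ring ketone (acetylide addition, then a 1,3-oxygen shift) was set aside. With the methyl-bearing sp2 carbon C5 on one flank and the gem-dimethyl carbon C1 on the other, neither isomer is favoured, and only Z can cyclise.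
- The geometry is therefore fixed while C5 is still a carbonyl. In alkylidene ketones 4–7 the C7 substituent should sit next to the small carbonyl and away from the quaternary carbon.
- A methyl nucleophile then adds to that carbonyl, and acid transposes the vinylogous ester (7 ⇒ 10). This installs the C5 methyl, C4=C5 and the C3 ketone in one operation without touching C6=C7.
- C8 is set by enantioselective alkynylation of aldehyde 5. C6=C7 comes from aldol condensation of vinylogous ester 1 with aldehyde 2.

**Aldehyde 16 (16 ⇒ 15 ⇒ 14).** The β,γ-unsaturated aldehyde is the anti-Markovnikov hydration product of the terminal alkyne of silyl ether 15, made from commercial enynol 14. The E trisubstituted alkene is bought, not made.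

**Stannane 30 (30 ⇒ 29 ⇒ 28 ⇒ 26 + 14 ⇒ 25 ⇒ 24).** The stannane comes from enynal 29 by stannyl-olefination. 29 is the oxidation product of diol 28, formed by joining enol triflate 26 to the alkyne of 14 (C6′–C7′ bond). 26 derives from hydroxy ketone 24, which carries C3′ from the chiral pool. Enynol 14 serves twice.

## Alternatives that were turned down

**Alternative 1: carbonylative closure of ring C as the organising step.**
- Disconnection: C9–C19 and C19–O, leading back to Z-β-iodoenone A2.
- Forward key step: Pd(PPh3)4, CO and Et3N convert A2 into ylidene butenolide A1 by oxidative addition at C9–I, CO insertion and capture of the acyl complex by the C11 enol oxygen.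
- For it: one operation builds the lactone, the C11=C12 bond and the attachment of C12–C15, from an alkyne-derived precursor, on well-precedented ground.
- Against it: it addresses the stereochemically easiest ring. A2 already contains ring B with C5 and C8 in place, so the quaternary ether and its relation to C8 are left to an unspecified earlier sequence.
- Comparison: on lactone construction this plan is as strong as anything available, and the chosen route uses the same reaction at step 14. What the chosen strategy offers in addition is a defined, catalytic entry to the C5/C8 pair, where the real uncertainty of the target lies.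

**Alternative 2: gold-catalysed closure of an allenol, axis-to-centre transfer.**
- Disconnection: the O–C8 bond, leading back to allenol A4 (free tertiary C5 hydroxyl, cumulated C6=C7=C8, butenolide on C8).
- Forward key step: Ph3PAuCl/AgOTf (monovalent gold) triggers 5-endo attack of the C5 oxygen on C8 to give dihydrofuran A3, with C6=C7 left in place.
- For it: cyclisation of α-hydroxyallenes is mild and reliable. C8 is set by transfer from the axis, not by face selection, and the quaternary carbinol C5 is made beforehand by ordinary carbonyl chemistry. On fidelity of the key step this plan is stronger than the chosen one.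
- Against it: the difficulty moves into A4. A single axial isomer of a trisubstituted allene whose ring terminus C6 lies between two fully substituted carbons must be made, which costs several stereocontrolled steps. A3 carries only a bare butenolide, so the ylidene chain still has to be attached by aldol and elimination, with its own Z/E question.
- Comparison: more steps before the key step and a second stereochemical problem (the axis). The chosen route reaches its precursor in six steps with one catalytic asymmetric reaction, and accepts a less certain ring closure in exchange.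

**Alternative 3: Ramberg–Bäcklund contraction of an oxathiane dioxide.**
- Disconnection: the C6=C7 bond, leading back to the trans-fused 1,4-oxathiane S,S-dioxide A6 (oxygen between C5 and C8, sulfonyl between C6 and C7).
- Forward key step: KOH and CBr2F2 on Al2O3 halogenate C7, the episulfone forms and loses SO2, giving dihydrofuran A5.
- For it: the position of the alkene and the ring size are fixed by construction, and nothing is reversible. C5 and C8 are set earlier and are spectators. On certainty of constitution it is stronger than the chosen plan.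
- Against it: A6 has four stereocentres and a six-membered ring that is built only to be contracted. The C5–O bond must still be made at a quaternary carbon, now without activation. The sulfonyl carbon C6 is neopentyl on both sides. Under KOH the C7 carbanion has a β-alkoxy leaving group at C8 (ring opening by elimination), and C8–H is propargylic and α to oxygen.
- Comparison: considerably longer and base-sensitive at the centre that matters. The chosen strategy forms ring B and the quaternary centre in one catalytic step from a precursor with a single stereocentre.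

Key step: step 7

Assumption and shorthand: hydroxy ketone 24 and E-enynol 14 are purchased as single isomers, and 2 is used as the anhydrous monomer obtained from its commercial aqueous solution. TMS, TES and TBS are trimethylsilyl, triethylsilyl and tert-butyldimethylsilyl, and HHB is the (2R,6S,7aR)-6-hydroxy-4,4,7a-trimethyl-2,4,5,6,7,7a-hexahydro-1-benzofuran-2-yl group.

## Route

### Rings A/B: steps 1–8

Step 1
Reactants: 1 3-ethoxy-5,5-dimethylcyclohex-2-en-1-one; 2 2,2-dimethoxyacetaldehyde
Product: 3 3-ethoxy-6-(1-hydroxy-2,2-dimethoxyethyl)-5,5-dimethylcyclohex-2-en-1-one (diastereomer mixture)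
Conditions: LiN(i-Pr)2, THF, −78 °C; then 2; aq. NH4Cl
Reagents that add atoms: none
Why: Kinetic deprotonation of the vinylogous ester is possible only at the α′ carbon (the future C6), and the cross-conjugated lithium enolate adds to the unhindered aldehyde (directed aldol reaction). Both new stereocentres are erased in step 2.

Step 2
Reactants: 3 3-ethoxy-6-(1-hydroxy-2,2-dimethoxyethyl)-5,5-dimethylcyclohex-2-en-1-one
Product: 4 (Z)-6-(2,2-dimethoxyethylidene)-3-ethoxy-5,5-dimethylcyclohex-2-en-1-one
Conditions: MsCl, Et3N, CH2Cl2, 0 °C; then DBU, rt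
Reagents that add atoms: none
Why: Mesylation and E1cB elimination give the exocyclic enone, and DBU lets the alkylidene equilibrate. The acetal carbon should settle next to the small ring carbonyl and away from the gem-dimethyl carbon (avoidance of allylic strain), which is the Z isomer that later places C8 beside C5.

Step 3
Reactants: 4 (Z)-6-(2,2-dimethoxyethylidene)-3-ethoxy-5,5-dimethylcyclohex-2-en-1-one
Product: 5 (Z)-2-(4-ethoxy-6,6-dimethyl-2-oxocyclohex-3-en-1-ylidene)acetaldehyde
Conditions: TsOH·H2O (cat.), acetone–H2O, rt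
Reagents that add atoms: water, O
Why: Acid hydrolysis of the allylic dimethyl acetal should be much faster than that of the vinylogous ester, so the enal is released selectively. The formyl group still faces the carbonyl, so Z remains the preferred geometry.

Step 4
Reactants: 5 (Z)-2-(4-ethoxy-6,6-dimethyl-2-oxocyclohex-3-en-1-ylidene)acetaldehyde
Product: 6 (Z)-3-ethoxy-6-[(R)-2-hydroxy-4-(trimethylsilyl)but-3-yn-1-ylidene]-5,5-dimethylcyclohex-2-en-1-one
Conditions: Me2Zn, HC≡CSiMe3, 2,6-bis{[(2S)-2-(hydroxydiphenylmethyl)pyrrolidin-1-yl]methyl}-4-methylphenol (20 mol%), Ph3PO (40 mol%), toluene, 0 °C; aq. NH4Cl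
Reagents that add atoms: trimethylsilylacetylene, C#C[Si](C)(C)C
Why: Dinuclear zinc–aminoalcohol catalysed enantioselective addition of an alkynylzinc to an α,β-unsaturated aldehyde (Trost alkynylation) creates C8. The (S,S)-ligand is planned for the R carbinol, with its antipode as the control should the sense prove opposite. The deactivated vinylogous-ester carbonyl does not compete.

Step 5
Reactants: 6 (Z)-3-ethoxy-6-[(R)-2-hydroxy-4-(trimethylsilyl)but-3-yn-1-ylidene]-5,5-dimethylcyclohex-2-en-1-one
Product: 7 (Z)-3-ethoxy-5,5-dimethyl-6-[(R)-2-(triethylsilyloxy)-4-(trimethylsilyl)but-3-yn-1-ylidene]cyclohex-2-en-1-one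
Conditions: Et3SiCl, imidazole, CH2Cl2, 0 °C
Reagents that add atoms: chlorotriethylsilane, CC[Si](Cl)(CC)CC
Why: Standard silyl ether formation. The masked C8 oxygen can neither quench the organometallic in step 6 nor capture the allylic cation there before the dienone has formed.

Step 6
Reactants: 7 (Z)-3-ethoxy-5,5-dimethyl-6-[(R)-2-(triethylsilyloxy)-4-(trimethylsilyl)but-3-yn-1-ylidene]cyclohex-2-en-1-one
Product: 10 (Z)-4-[(R)-2-hydroxy-4-(trimethylsilyl)but-3-yn-1-ylidene]-3,5,5-trimethylcyclohex-2-en-1-one, via tertiary carbinol 8 (not isolated), via silyl-protected dienone 9 (not isolated)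
Conditions: MeLi, CeCl3, THF, −78 °C; then 1 M HCl, THF, 0 °C → rt
Reagents that add atoms: methyllithium, C[Li]; water, O
Why: Stork–Danheiser transposition: 1,2-addition of the methylcerium reagent gives 8, which ionises in acid to the ethoxy-stabilised cation, takes up water at C3 and loses ethanol to give enone 9 with the methyl on C5. The same acid then cleaves the triethylsilyl ether. C6=C7 is a spectator, so its Z geometry should be carried over kinetically.

Step 7
Reactants: 10 (Z)-4-[(R)-2-hydroxy-4-(trimethylsilyl)but-3-yn-1-ylidene]-3,5,5-trimethylcyclohex-2-en-1-one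
Product: 11 (2R,7aR)-4,4,7a-trimethyl-2-[(trimethylsilyl)ethynyl]-2,4,7,7a-tetrahydro-1-benzofuran-6(5H)-one
Conditions: 3-{[3,5-bis(trifluoromethyl)phenyl]amino}-4-{[(8α,9S)-6′-methoxycinchonan-9-yl]amino}cyclobut-3-ene-1,2-dione (10 mol%), toluene, 4 Å MS, rt
Reagents that add atoms: none
Why: The quinuclidine nitrogen of the catalyst acts as a general base on the C8 hydroxyl while the squaramide N–H pair binds the C3 carbonyl; the oxygen adds to C5, the β-carbon of the C3(=O)–C4=C5 enone, and protonation at C4 gives the β-alkoxy ketone. The closest known class is the bifunctional amine–thiourea or amine–squaramide cycloetherification of hydroxy enones, used here at its limit because a fully substituted ether carbon is formed on a dienone. Ring B closes in 5-exo-trig mode around the existing C6=C7 bond, and only the Z geometry brings the oxygen within reach of C5. The new centre C5 is controlled by the preset C8 centre together with the catalyst: in the closing conformer the small C8–H turns toward the C5 methyl to avoid allylic strain and the alkynyl group points outward, which translates into the 2,5-trans arrangement (5R from 8R). The quinine-derived catalyst is proposed as the matched partner and its quinidine-derived pseudo-enantiomer is the control. The step needs face selectivity at C5 and site selectivity for C5 over C7; the latter is inherent, since attack at C7 would give an oxirane. The addition is reversible, so a wrong C5 epimer can return through 10, and loss of the C5-methyl/C8 allylic strain of the Z-dienone helps the forward direction. Step 8 then removes the retro-Michael path.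

Step 8
Reactants: 11 (2R,7aR)-4,4,7a-trimethyl-2-[(trimethylsilyl)ethynyl]-2,4,7,7a-tetrahydro-1-benzofuran-6(5H)-one
Product: 13 (2R,6S,7aR)-2-ethynyl-4,4,7a-trimethyl-2,4,5,6,7,7a-hexahydro-1-benzofuran-6-ol, via silylalkynyl alcohol 12 (not isolated)
Conditions: LiBH(s-Bu)3, THF, −78 °C; then NaOH, H2O2, MeOH, 0 °C → rt
Reagents that add atoms: none
Why: The C5 methyl (axial, because the C5–O bond must lie in the plane of ring B) and the axial C1 methyl shield one face of the C3 carbonyl. The bulky hydride should therefore attack from the other side and give the axial 3S alcohol cis to the C5 methyl (substrate-controlled ketone reduction). Methanolic NaOH in the oxidative work-up cleaves the alkynyl C–Si bond.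

### C11–C15 aldehyde: steps 9–10

Step 9
Reactants: 14 (E)-3-methylpent-2-en-4-yn-1-ol
Product: 15 tert-butyldimethyl{[(E)-3-methylpent-2-en-4-yn-1-yl]oxy}silane
Conditions: t-BuMe2SiCl, imidazole, CH2Cl2, rt
Reagents that add atoms: tert-butyldimethylsilyl chloride, CC(C)(C)[Si](C)(C)Cl
Why: Routine silylation of a primary allylic alcohol. The TBS ether is chosen to survive organometallic, iodide and carbonylation conditions.

Step 10
Reactants: 15 tert-butyldimethyl{[(E)-3-methylpent-2-en-4-yn-1-yl]oxy}silane
Product: 16 (E)-5-[(tert-butyldimethylsilyl)oxy]-3-methylpent-3-enal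
Conditions: Cy2BH, THF, 0 °C; then H2O2, pH 7 phosphate buffer, 0 °C
Reagents that add atoms: hydrogen peroxide, OO
Why: Anti-Markovnikov monohydroboration of the terminal alkyne of a conjugated enyne with a dialkylborane, then oxidation of the dienylborane, gives the enol and hence the β,γ-unsaturated aldehyde. Buffering keeps the alkene out of conjugation, and the trisubstituted E alkene is not touched.

### Ring C and the C15′ iodide: steps 11–17

Step 11
Reactants: 13 (2R,6S,7aR)-2-ethynyl-4,4,7a-trimethyl-2,4,5,6,7,7a-hexahydro-1-benzofuran-6-ol; 16 (E)-5-[(tert-butyldimethylsilyl)oxy]-3-methylpent-3-enal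
Product: 17 (E)-7-[(tert-butyldimethylsilyl)oxy]-1-(HHB)-5-methylhept-5-en-1-yn-3-ol (C11 epimers)
Conditions: n-BuLi (2.1 equiv), THF, −78 °C; CeCl3; then 16, −78 °C; aq. NH4Cl
Reagents that add atoms: none
Why: The first equivalent of base is taken by the C3 hydroxyl and the second forms the acetylide. Transmetalation to cerium lowers basicity so that 1,2-addition should outrun enolisation of the doubly activated α-CH2 (Imamoto-type organocerium addition). The new carbinol centre is oxidised away in step 12.

Step 12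
Reactants: 17 (E)-7-[(tert-butyldimethylsilyl)oxy]-1-(HHB)-5-methylhept-5-en-1-yn-3-ol
Product: 18 (E)-7-[(tert-butyldimethylsilyl)oxy]-1-(HHB)-5-methylhept-5-en-1-yn-3-one
Conditions: MnO2, CH2Cl2, rt
Reagents that add atoms: none
Why: Activated MnO2 oxidises the propargylic alcohol and leaves the saturated, hindered C3 alcohol alone, so no protection of C3–OH is needed.

Step 13
Reactants: 18 (E)-7-[(tert-butyldimethylsilyl)oxy]-1-(HHB)-5-methylhept-5-en-1-yn-3-one
Product: 19 (1Z,5E)-7-[(tert-butyldimethylsilyl)oxy]-1-(HHB)-1-iodo-5-methylhepta-1,5-dien-3-one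
Conditions: LiI, AcOH, MeCN, rt, dark
Reagents that add atoms: lithium iodide, [Li+].[I-]
Why: Conjugate hydroiodination of an ynone: iodide adds to C9 and anti protonation at C10 gives the Z-β-iodoenone, with iodine and the C11 carbonyl cis as required for lactonisation. Acetic acid is weak enough for the allylic ethers.

Step 14
Reactants: 19 (1Z,5E)-7-[(tert-butyldimethylsilyl)oxy]-1-(HHB)-1-iodo-5-methylhepta-1,5-dien-3-one
Product: 20 (Z)-5-{(E)-4-[(tert-butyldimethylsilyl)oxy]-2-methylbut-2-en-1-ylidene}-3-(HHB)furan-2(5H)-one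
Conditions: Pd(PPh3)4 (5 mol%), CO (1 atm), Et3N, THF, 50 °C
Reagents that add atoms: carbon monoxide, [C-]#[O+]
Why: Carbonylative lactonisation of a Z-β-iodoenone: zerovalent palladium inserts into C9–I, CO inserts, and the enol oxygen of the C11 ketone (enolised toward the doubly activated C12) captures the acyl complex. This closes ring C and creates C11=C12; the Z ylidene, with the chain on the side of the ring oxygen, is the less strained isomer.

Step 15
Reactants: 20 (Z)-5-{(E)-4-[(tert-butyldimethylsilyl)oxy]-2-methylbut-2-en-1-ylidene}-3-(HHB)furan-2(5H)-one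
Product: 21 (Z)-5-[(E)-4-hydroxy-2-methylbut-2-en-1-ylidene]-3-(HHB)furan-2(5H)-one
Conditions: HF·pyridine, pyridine, THF, 0 °C
Reagents that add atoms: none
Why: Buffered fluoride removes the primary allylic silyl ether under nearly neutral conditions, which the ylidene lactone and the C8 ether should tolerate.

Step 16
Reactants: 21 (Z)-5-[(E)-4-hydroxy-2-methylbut-2-en-1-ylidene]-3-(HHB)furan-2(5H)-one
Product: 22 (2E,4Z)-4-[4-(HHB)-5-oxofuran-2(5H)-ylidene]-3-methylbut-2-enal
Conditions: MnO2, CH2Cl2, rt
Reagents that add atoms: none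
Why: Chemoselective allylic oxidation; the secondary C3 alcohol is not activated and stays.

Step 17
Reactants: 22 (2E,4Z)-4-[4-(HHB)-5-oxofuran-2(5H)-ylidene]-3-methylbut-2-enal
Product: 23 (Z)-3-(HHB)-5-[(2E,4E)-5-iodo-2-methylpenta-2,4-dien-1-ylidene]furan-2(5H)-one
Conditions: CrCl2, CHI3, THF–dioxane, 0 °C → rt
Reagents that add atoms: iodoform, IC(I)I
Why: Takai iodo-olefination adds C15′ as an E-alkenyl iodide under non-basic conditions that tolerate the lactone and the free hydroxyl.

### Ring D stannane: steps 18–22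

Step 18
Reactants: 24 (4R,6R)-4-hydroxy-2,2,6-trimethylcyclohexan-1-one
Product: 25 (4R,6R)-2,2,6-trimethyl-4-[(triethylsilyl)oxy]cyclohexan-1-one
Conditions: Et3SiCl, imidazole, DMF, rt
Reagents that add atoms: chlorotriethylsilane, CC[Si](Cl)(CC)CC
Why: The hydroxyl is masked for the enolate step only. A triethylsilyl ether is chosen because it can be removed in the flask of step 20.

Step 19
Reactants: 25 (4R,6R)-2,2,6-trimethyl-4-[(triethylsilyl)oxy]cyclohexan-1-one
Product: 26 (R)-2,6,6-trimethyl-4-[(triethylsilyl)oxy]cyclohex-1-en-1-yl trifluoromethanesulfonate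
Conditions: LiN(i-Pr)2, THF, −78 °C; then PhNTf2, −78 °C → rt
Reagents that add atoms: N-phenylbis(trifluoromethanesulfonimide), O=S(=O)(N(c1ccccc1)S(=O)(=O)C(F)(F)F)C(F)(F)F
Why: The ketone has a single enolisable position, so only the tetrasubstituted enolate can form; it is trapped on oxygen as the enol triflate. The methyl-bearing stereocentre is erased and the carbinol centre (the future C3′) is untouched.

Step 20
Reactants: 26 (R)-2,6,6-trimethyl-4-[(triethylsilyl)oxy]cyclohex-1-en-1-yl trifluoromethanesulfonate; 14 (E)-3-methylpent-2-en-4-yn-1-ol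
Product: 28 (R)-4-[(E)-5-hydroxy-3-methylpent-3-en-1-yn-1-yl]-3,5,5-trimethylcyclohex-3-en-1-ol, via silyl ether 27 (not isolated)
Conditions: Pd(PPh3)4 (5 mol%), CuI (10 mol%), Et3N, DMF, rt; then Bu4NF, THF, rt
Reagents that add atoms: none
Why: Sonogashira coupling of a hindered enol triflate with a terminal enyne forms the C6′–C7′ bond with the E alkene of 14 retained. Fluoride added to the same flask removes the silyl group so that no protecting group reaches the end.

Step 21
Reactants: 28 (R)-4-[(E)-5-hydroxy-3-methylpent-3-en-1-yn-1-yl]-3,5,5-trimethylcyclohex-3-en-1-ol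
Product: 29 (E)-5-[(R)-4-hydroxy-2,6,6-trimethylcyclohex-1-en-1-yl]-3-methylpent-2-en-4-ynal
Conditions: MnO2, CH2Cl2, rt
Reagents that add atoms: none
Why: Selective oxidation of the primary allylic alcohol in the presence of the secondary ring alcohol.

Step 22
Reactants: 29 (E)-5-[(R)-4-hydroxy-2,6,6-trimethylcyclohex-1-en-1-yl]-3-methylpent-2-en-4-ynal
Product: 30 (R)-3,5,5-trimethyl-4-[(3E,5E)-3-methyl-6-(tributylstannyl)hexa-3,5-dien-1-yn-1-yl]cyclohex-3-en-1-ol
Conditions: CrCl2, Bu3SnCHBr2, LiI, THF–DMF, rt
Reagents that add atoms: tributyl(dibromomethyl)stannane, CCCC[Sn](CCCC)(CCCC)C(Br)Br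
Why: Hodgson–Takai stannyl-olefination converts the aldehyde into the E-alkenylstannane (adding C14′) without base, so the C9′=C12′ geometry is not disturbed.

### Union: step 23

Step 23
Reactants: 23 (Z)-3-(HHB)-5-[(2E,4E)-5-iodo-2-methylpenta-2,4-dien-1-ylidene]furan-2(5H)-one; 30 (R)-3,5,5-trimethyl-4-[(3E,5E)-3-methyl-6-(tributylstannyl)hexa-3,5-dien-1-yn-1-yl]cyclohex-3-en-1-ol
Product: 31 (Z)-3-(HHB)-5-{(2E,4E,6E,8E)-11-[(R)-4-hydroxy-2,6,6-trimethylcyclohex-1-en-1-yl]-2,9-dimethylundeca-2,4,6,8-tetraen-10-yn-1-ylidene}furan-2(5H)-one (CNP0300047.2)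
Conditions: Pd2(dba)3 (5 mol%), AsPh3, DMF, rt, dark
Reagents that add atoms: none
Why: Stille coupling joins C15′ to C14′ with retention at both alkenes under base-free conditions that suit the ylidene lactone. No protecting group remains and no isomerisation step is needed, so the E geometry at C9′=C12′ is preserved.

## Compound list

1 | 3-ethoxy-5,5-dimethylcyclohex-2-en-1-one | CCOC1=CC(=O)CC(C)(C)C1 | starting material
2 | 2,2-dimethoxyacetaldehyde | COC(OC)C=O | starting material
3 | 3-ethoxy-6-(1-hydroxy-2,2-dimethoxyethyl)-5,5-dimethylcyclohex-2-en-1-one | CCOC1=CC(=O)C(C(O)C(OC)OC)C(C)(C)C1 | intermediate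
4 | (Z)-6-(2,2-dimethoxyethylidene)-3-ethoxy-5,5-dimethylcyclohex-2-en-1-one | CCOC1=CC(=O)/C(=C\C(OC)OC)C(C)(C)C1 | intermediate
5 | (Z)-2-(4-ethoxy-6,6-dimethyl-2-oxocyclohex-3-en-1-ylidene)acetaldehyde | CCOC1=CC(=O)/C(=C\C=O)C(C)(C)C1 | intermediate
6 | (Z)-3-ethoxy-6-[(R)-2-hydroxy-4-(trimethylsilyl)but-3-yn-1-ylidene]-5,5-dimethylcyclohex-2-en-1-one | CCOC1=CC(=O)/C(=C\[C@@H](O)C#C[Si](C)(C)C)C(C)(C)C1 | intermediate
7 | (Z)-3-ethoxy-5,5-dimethyl-6-[(R)-2-(triethylsilyloxy)-4-(trimethylsilyl)but-3-yn-1-ylidene]cyclohex-2-en-1-one | CCOC1=CC(=O)/C(=C\[C@@H](O[Si](CC)(CC)CC)C#C[Si](C)(C)C)C(C)(C)C1 | intermediate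
8 | (Z)-3-ethoxy-1,5,5-trimethyl-6-[(R)-2-(triethylsilyloxy)-4-(trimethylsilyl)but-3-yn-1-ylidene]cyclohex-2-en-1-ol (C1 epimers) | CCOC1=CC(C)(O)/C(=C\[C@@H](O[Si](CC)(CC)CC)C#C[Si](C)(C)C)C(C)(C)C1 | intermediate (not isolated)
9 | (Z)-3,5,5-trimethyl-4-[(R)-2-(triethylsilyloxy)-4-(trimethylsilyl)but-3-yn-1-ylidene]cyclohex-2-en-1-one | O=C1C=C(C)/C(=C\[C@@H](O[Si](CC)(CC)CC)C#C[Si](C)(C)C)C(C)(C)C1 | intermediate (not isolated)
10 | (Z)-4-[(R)-2-hydroxy-4-(trimethylsilyl)but-3-yn-1-ylidene]-3,5,5-trimethylcyclohex-2-en-1-one | O=C1C=C(C)/C(=C\[C@@H](O)C#C[Si](C)(C)C)C(C)(C)C1 | intermediate (key-step precursor)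
11 | (2R,7aR)-4,4,7a-trimethyl-2-[(trimethylsilyl)ethynyl]-2,4,7,7a-tetrahydro-1-benzofuran-6(5H)-one | C[Si](C)(C)C#C[C@H]1C=C2C(C)(C)CC(=O)C[C@@]2(C)O1 | intermediate (key-step product)
12 | (2R,6S,7aR)-4,4,7a-trimethyl-2-[(trimethylsilyl)ethynyl]-2,4,5,6,7,7a-hexahydro-1-benzofuran-6-ol | C[Si](C)(C)C#C[C@H]1C=C2C(C)(C)C[C@H](O)C[C@@]2(C)O1 | intermediate (not isolated)
13 | (2R,6S,7aR)-2-ethynyl-4,4,7a-trimethyl-2,4,5,6,7,7a-hexahydro-1-benzofuran-6-ol | C#C[C@H]1C=C2C(C)(C)C[C@H](O)C[C@@]2(C)O1 | intermediate
14 | (E)-3-methylpent-2-en-4-yn-1-ol | C#C/C(C)=C/CO | starting material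
15 | tert-butyldimethyl{[(E)-3-methylpent-2-en-4-yn-1-yl]oxy}silane | C#C/C(C)=C/CO[Si](C)(C)C(C)(C)C | intermediate
16 | (E)-5-[(tert-butyldimethylsilyl)oxy]-3-methylpent-3-enal | O=CC/C(C)=C/CO[Si](C)(C)C(C)(C)C | intermediate
17 | (E)-7-[(tert-butyldimethylsilyl)oxy]-1-[(2R,6S,7aR)-6-hydroxy-4,4,7a-trimethyl-2,4,5,6,7,7a-hexahydro-1-benzofuran-2-yl]-5-methylhept-5-en-1-yn-3-ol (C3 epimers) | CC(C)(C)[Si](C)(C)OC/C=C(C)/CC(O)C#C[C@H]1C=C2C(C)(C)C[C@H](O)C[C@@]2(C)O1 | intermediate
18 | (E)-7-[(tert-butyldimethylsilyl)oxy]-1-[(2R,6S,7aR)-6-hydroxy-4,4,7a-trimethyl-2,4,5,6,7,7a-hexahydro-1-benzofuran-2-yl]-5-methylhept-5-en-1-yn-3-one | CC(C)(C)[Si](C)(C)OC/C=C(C)/CC(=O)C#C[C@H]1C=C2C(C)(C)C[C@H](O)C[C@@]2(C)O1 | intermediate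
19 | (1Z,5E)-7-[(tert-butyldimethylsilyl)oxy]-1-[(2R,6S,7aR)-6-hydroxy-4,4,7a-trimethyl-2,4,5,6,7,7a-hexahydro-1-benzofuran-2-yl]-1-iodo-5-methylhepta-1,5-dien-3-one | CC(C)(C)[Si](C)(C)OC/C=C(C)/CC(=O)/C=C(\I)[C@H]1C=C2C(C)(C)C[C@H](O)C[C@@]2(C)O1 | intermediate
20 | (Z)-5-{(E)-4-[(tert-butyldimethylsilyl)oxy]-2-methylbut-2-en-1-ylidene}-3-[(2R,6S,7aR)-6-hydroxy-4,4,7a-trimethyl-2,4,5,6,7,7a-hexahydro-1-benzofuran-2-yl]furan-2(5H)-one | CC(C)(C)[Si](C)(C)OC/C=C(C)/C=C1/C=C([C@H]2C=C3C(C)(C)C[C@H](O)C[C@@]3(C)O2)C(=O)O1 | intermediate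
21 | (Z)-5-[(E)-4-hydroxy-2-methylbut-2-en-1-ylidene]-3-[(2R,6S,7aR)-6-hydroxy-4,4,7a-trimethyl-2,4,5,6,7,7a-hexahydro-1-benzofuran-2-yl]furan-2(5H)-one | OC/C=C(C)/C=C1/C=C([C@H]2C=C3C(C)(C)C[C@H](O)C[C@@]3(C)O2)C(=O)O1 | intermediate
22 | (2E,4Z)-4-{4-[(2R,6S,7aR)-6-hydroxy-4,4,7a-trimethyl-2,4,5,6,7,7a-hexahydro-1-benzofuran-2-yl]-5-oxofuran-2(5H)-ylidene}-3-methylbut-2-enal | O=C/C=C(C)/C=C1/C=C([C@H]2C=C3C(C)(C)C[C@H](O)C[C@@]3(C)O2)C(=O)O1 | intermediate
23 | (Z)-3-[(2R,6S,7aR)-6-hydroxy-4,4,7a-trimethyl-2,4,5,6,7,7a-hexahydro-1-benzofuran-2-yl]-5-[(2E,4E)-5-iodo-2-methylpenta-2,4-dien-1-ylidene]furan-2(5H)-one | I/C=C/C=C(C)/C=C1/C=C([C@H]2C=C3C(C)(C)C[C@H](O)C[C@@]3(C)O2)C(=O)O1 | intermediate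
24 | (4R,6R)-4-hydroxy-2,2,6-trimethylcyclohexan-1-one | C[C@@H]1C[C@@H](O)CC(C)(C)C1=O | starting material
25 | (4R,6R)-2,2,6-trimethyl-4-[(triethylsilyl)oxy]cyclohexan-1-one | C[C@@H]1C[C@@H](O[Si](CC)(CC)CC)CC(C)(C)C1=O | intermediate
26 | (R)-2,6,6-trimethyl-4-[(triethylsilyl)oxy]cyclohex-1-en-1-yl trifluoromethanesulfonate | CC1=C(OS(=O)(=O)C(F)(F)F)C(C)(C)C[C@H](O[Si](CC)(CC)CC)C1 | intermediate
27 | (E)-3-methyl-5-{(R)-2,6,6-trimethyl-4-[(triethylsilyl)oxy]cyclohex-1-en-1-yl}pent-2-en-4-yn-1-ol | CC1=C(C#C/C(C)=C/CO)C(C)(C)C[C@H](O[Si](CC)(CC)CC)C1 | intermediate (not isolated)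
28 | (R)-4-[(E)-5-hydroxy-3-methylpent-3-en-1-yn-1-yl]-3,5,5-trimethylcyclohex-3-en-1-ol | CC1=C(C#C/C(C)=C/CO)C(C)(C)C[C@H](O)C1 | intermediate
29 | (E)-5-[(R)-4-hydroxy-2,6,6-trimethylcyclohex-1-en-1-yl]-3-methylpent-2-en-4-ynal | CC1=C(C#C/C(C)=C/C=O)C(C)(C)C[C@H](O)C1 | intermediate
30 | (R)-3,5,5-trimethyl-4-[(3E,5E)-3-methyl-6-(tributylstannyl)hexa-3,5-dien-1-yn-1-yl]cyclohex-3-en-1-ol | CC1=C(C#C/C(C)=C/C=C/[Sn](CCCC)(CCCC)CCCC)C(C)(C)C[C@H](O)C1 | intermediate
31 | (Z)-3-[(2R,6S,7aR)-6-hydroxy-4,4,7a-trimethyl-2,4,5,6,7,7a-hexahydro-1-benzofuran-2-yl]-5-{(2E,4E,6E,8E)-11-[(R)-4-hydroxy-2,6,6-trimethylcyclohex-1-en-1-yl]-2,9-dimethylundeca-2,4,6,8-tetraen-10-yn-1-ylidene}furan-2(5H)-one | CC1=C(C#C/C(C)=C/C=C/C=C/C=C(C)/C=C2/C=C([C@H]3C=C4C(C)(C)C[C@H](O)C[C@@]4(C)O3)C(=O)O2)C(C)(C)C[C@H](O)C1 | target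

## Step count and least certain steps

Total: 23 steps. Longest linear sequence: 16 steps (steps 1–8, 11–17 and 23).

**Step 7 (key step).** Three processes can defeat it:
- insufficient face selectivity at C5, because the 2,5-cis and 2,5-trans ethers differ little in energy and a fully substituted β-carbon reacts slowly;
- drift of the Z alkene to the E isomer, which cannot cyclise;
- base-induced prototropy from the doubly activated C8–H, which would destroy the C8 centre.

Fallback: from 6, without silylation, the methylcerium reagent gives the diol (Z)-3-ethoxy-6-[(R)-2-hydroxy-4-(trimethylsilyl)but-3-yn-1-ylidene]-1,5,5-trimethylcyclohex-2-en-1-ol F1. Under anhydrous acid (pyridinium tosylate, CH2Cl2, molecular sieves) its tertiary bis-allylic carbinol ionises, and the Z-disposed C8 hydroxyl captures the C5 terminus of the ethoxy-stabilised cation. This is the same kind of closure as the acid-induced epoxide-to-furanoid rearrangement of carotenoids. The product is the enol ether (2R)-6-ethoxy-4,4,7a-trimethyl-2-[(trimethylsilyl)ethynyl]-2,4,5,7a-tetrahydro-1-benzofuran F2, formed as both C5 epimers. Aqueous acid hydrolyses it to 11 and its epimer (2R,7aS)-4,4,7a-trimethyl-2-[(trimethylsilyl)ethynyl]-2,4,7,7a-tetrahydro-1-benzofuran-6(5H)-one F3, which are separated. The fallback rejoins the route at 11.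

**Step 4.** The enantioselectivity of the alkynylation may be low, because the aldehyde is a β,β-disubstituted enal carrying a second carbonyl that can bind zinc. Fallback: from 5, LiC≡CSiMe3 (THF, −78 °C) gives the racemic carbinol (Z)-3-ethoxy-6-[2-hydroxy-4-(trimethylsilyl)but-3-yn-1-ylidene]-5,5-dimethylcyclohex-2-en-1-one F4. MnO2 oxidises it to the ynone (Z)-3-ethoxy-5,5-dimethyl-6-[2-oxo-4-(trimethylsilyl)but-3-yn-1-ylidene]cyclohex-2-en-1-one F5. Noyori transfer hydrogenation with RuCl[(R,R)-TsDPEN](p-cymene) and HCO2H/Et3N then sets C8 by the well-established ynone reduction and returns to 6.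

**Step 6.** During the acid phase the allylic cation may be intercepted by the C8 oxygen before water adds at C3, the C6=C7 bond may lose its geometry while the cation lives, and the C8 carbinol may ionise. Fallback: from 4, the methylcerium addition and an aqueous oxalic acid work-up are run on the acetal itself, which performs the transposition and the acetal hydrolysis together. The product is (Z)-2-(2,6,6-trimethyl-4-oxocyclohex-2-en-1-ylidene)acetaldehyde F6. The zinc-catalysed alkynylation of step 4 is then carried out on F6 and gives 10 directly. No C8 oxygen is present in the cationic step; the cost is that the Z aldehyde is no longer thermodynamically biased and must be used at once.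

**Step 11.** The metal acetylide may enolise aldehyde 16 (α-CH2 activated by both the carbonyl and the alkene), returning starting materials or the conjugated enal. Fallback: from 16, NaClO2/NaH2PO4 oxidation gives (E)-5-[(tert-butyldimethylsilyl)oxy]-3-methylpent-3-enoic acid F7, and EtSH with a carbodiimide gives the thioester S-ethyl (E)-5-[(tert-butyldimethylsilyl)oxy]-3-methylpent-3-enethioate F8. Coupling of this thioester with alkyne 13 (PdCl2(dppf), CuI, P(2-furyl)3, Et3N, DMF) gives ynone 18 directly, without a carbonyl addition and without step 12.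

**Step 14.** The acylpalladium intermediate may be captured slowly, giving reduction or oligomeric esters instead of ring C, or the ylidene may form as an E/Z mixture. Fallback: from 19, carbonylation in the presence of water (PdCl2(PPh3)2, CO, H2O, Et3N) gives the acid (2Z,6E)-8-[(tert-butyldimethylsilyl)oxy]-2-[(2R,6S,7aR)-6-hydroxy-4,4,7a-trimethyl-2,4,5,6,7,7a-hexahydro-1-benzofuran-2-yl]-6-methyl-4-oxoocta-2,6-dienoic acid F9. A separate carbodiimide-mediated enol lactonisation then closes it to 20, so that C–C and C–O bond formation are no longer coupled in one catalytic cycle.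

## Further compounds

F1 | step 7 | (Z)-3-ethoxy-6-[(R)-2-hydroxy-4-(trimethylsilyl)but-3-yn-1-ylidene]-1,5,5-trimethylcyclohex-2-en-1-ol | CCOC1=CC(C)(O)/C(=C\[C@@H](O)C#C[Si](C)(C)C)C(C)(C)C1
F2 | step 7 | (2R)-6-ethoxy-4,4,7a-trimethyl-2-[(trimethylsilyl)ethynyl]-2,4,5,7a-tetrahydro-1-benzofuran (7a epimers) | CCOC1=CC2(C)O[C@@H](C#C[Si](C)(C)C)C=C2C(C)(C)C1
F3 | step 7 | (2R,7aS)-4,4,7a-trimethyl-2-[(trimethylsilyl)ethynyl]-2,4,7,7a-tetrahydro-1-benzofuran-6(5H)-one | C[Si](C)(C)C#C[C@H]1C=C2C(C)(C)CC(=O)C[C@]2(C)O1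
F4 | step 4 | (Z)-3-ethoxy-6-[2-hydroxy-4-(trimethylsilyl)but-3-yn-1-ylidene]-5,5-dimethylcyclohex-2-en-1-one (racemic) | CCOC1=CC(=O)/C(=C\C(O)C#C[Si](C)(C)C)C(C)(C)C1
F5 | step 4 | (Z)-3-ethoxy-5,5-dimethyl-6-[2-oxo-4-(trimethylsilyl)but-3-yn-1-ylidene]cyclohex-2-en-1-one | CCOC1=CC(=O)/C(=C\C(=O)C#C[Si](C)(C)C)C(C)(C)C1
F6 | step 6 | (Z)-2-(2,6,6-trimethyl-4-oxocyclohex-2-en-1-ylidene)acetaldehyde | O=C1C=C(C)/C(=C\C=O)C(C)(C)C1
F7 | step 11 | (E)-5-[(tert-butyldimethylsilyl)oxy]-3-methylpent-3-enoic acid | OC(=O)C/C(C)=C/CO[Si](C)(C)C(C)(C)C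
F8 | step 11 | S-ethyl (E)-5-[(tert-butyldimethylsilyl)oxy]-3-methylpent-3-enethioate | CCSC(=O)C/C(C)=C/CO[Si](C)(C)C(C)(C)C
F9 | step 14 | (2Z,6E)-8-[(tert-butyldimethylsilyl)oxy]-2-[(2R,6S,7aR)-6-hydroxy-4,4,7a-trimethyl-2,4,5,6,7,7a-hexahydro-1-benzofuran-2-yl]-6-methyl-4-oxoocta-2,6-dienoic acid | OC(=O)/C(=C\C(=O)C/C(C)=C/CO[Si](C)(C)C(C)(C)C)[C@H]1C=C2C(C)(C)C[C@H](O)C[C@@]2(C)O1
A1 | alternative 1 | (Z)-5-{(E)-4-[(tert-butyldimethylsilyl)oxy]-2-methylbut-2-en-1-ylidene}-3-{(2R,6S,7aR)-6-[(tert-butyldimethylsilyl)oxy]-4,4,7a-trimethyl-2,4,5,6,7,7a-hexahydro-1-benzofuran-2-yl}furan-2(5H)-one | CC(C)(C)[Si](C)(C)OC/C=C(C)/C=C1/C=C([C@H]2C=C3C(C)(C)C[C@H](O[Si](C)(C)C(C)(C)C)C[C@@]3(C)O2)C(=O)O1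
A2 | alternative 1 | (1Z,5E)-7-[(tert-butyldimethylsilyl)oxy]-1-{(2R,6S,7aR)-6-[(tert-butyldimethylsilyl)oxy]-4,4,7a-trimethyl-2,4,5,6,7,7a-hexahydro-1-benzofuran-2-yl}-1-iodo-5-methylhepta-1,5-dien-3-one | CC(C)(C)[Si](C)(C)OC/C=C(C)/CC(=O)/C=C(\I)[C@H]1C=C2C(C)(C)C[C@H](O[Si](C)(C)C(C)(C)C)C[C@@]2(C)O1
A3 | alternative 2 | 3-[(2R,6S,7aR)-6-hydroxy-4,4,7a-trimethyl-2,4,5,6,7,7a-hexahydro-1-benzofuran-2-yl]furan-2(5H)-one | O=C1OCC=C1[C@H]2C=C3C(C)(C)C[C@H](O)C[C@@]3(C)O2
A4 | alternative 2 | 3-{(aS)-2-[(2R,4S)-2,4-dihydroxy-2,6,6-trimethylcyclohexylidene]ethenyl}furan-2(5H)-one | O=C1OCC=C1C([H])=[C@]=C2C(C)(C)C[C@H](O)C[C@@]2(C)O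
A5 | alternative 3 | tert-butyldimethyl{[(2R,6S,7aR)-4,4,7a-trimethyl-2-[(triisopropylsilyl)ethynyl]-2,4,5,6,7,7a-hexahydro-1-benzofuran-6-yl]oxy}silane | CC(C)[Si](C(C)C)(C(C)C)C#C[C@H]1C=C2C(C)(C)C[C@H](O[Si](C)(C)C(C)(C)C)C[C@@]2(C)O1
A6 | alternative 3 | (2S,4aR,7S,8aR)-7-[(tert-butyldimethylsilyl)oxy]-5,5,8a-trimethyl-2-[(triisopropylsilyl)ethynyl]octahydro-1,4-benzoxathiine 4,4-dioxide | CC(C)[Si](C(C)C)(C(C)C)C#C[C@H]1CS(=O)(=O)[C@@H]2C(C)(C)C[C@H](O[Si](C)(C)C(C)(C)C)C[C@@]2(C)O1
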